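**Strategy**

The C2-symmetric tetraene is cut at the central C–C bond of the butadiene bridge; each cyclohexene ring is traced to a cyclopentanone. The key step inserts a carbenoid carbon (from CH2Br2) between the carbonyl carbon and the quaternary ring carbon (bearing methyl and the epoxyethyl chain) of an enantioenriched 2,2-disubstituted 3-silyloxycyclopentanone. It exploits the higher migratory aptitude of that quaternary carbon, which sits next to the ring alkene CH in each six-membered ring: one flask gives the ring-enlarged, regiodefined enolate, and its triflate places C=C and coupling handle at the diene-bearing ring carbon. The precursor arises by desymmetrising reduction of a 2-methyl-2-homoprenylcyclopentane-1,3-dione.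

Key step: step 5

Remark: the oxazaborolidine reduction of 6 is taken to deliver hydride to the ring face anti to the longer C2 substituent, as with other 2-alkyl-2-methylcyclopentane-1,3-diones; the carbinol formed there is re-oxidised later, so only the quaternary centre rests on this.

**Route**

Step 1
Reactants: 1 2-methylcyclopentane-1,3-dione; 2 acrolein
Product: 3 3-(1-methyl-2,5-dioxocyclopentyl)propanal
Conditions: H2O, rt
Reagents that add atoms: none
Why: Michael addition of the enolised 1,3-dione to acrolein in water should give C-alkylation at C2 only, creating the (still prochiral) quaternary carbon; no stereocentre is formed.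

Step 2
Reactants: 3 3-(1-methyl-2,5-dioxocyclopentyl)propanal; 4 isopropyltriphenylphosphonium iodide
Product: 6 2-methyl-2-(4-methylpent-3-en-1-yl)cyclopentane-1,3-dione, via isopropylidenetriphenylphosphorane 5 (not isolated)
Conditions: 4, n-BuLi, THF, 0 °C; then 3, −78 → 0 °C
Reagents that add atoms: none
Why: Wittig olefination: the unstabilised ylide should attack the aldehyde far faster than the two hindered ring ketones at low temperature, and the gem-dimethyl alkene has no geometry to control.

Step 3
Reactants: 6 2-methyl-2-(4-methylpent-3-en-1-yl)cyclopentane-1,3-dione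
Product: 7 (2R,3R)-3-hydroxy-2-methyl-2-(4-methylpent-3-en-1-yl)cyclopentan-1-one
Conditions: (S)-2-methyl-CBS-oxazaborolidine (20 mol %), catecholborane, toluene, −78 → −40 °C
Reagents that add atoms: none
Why: CBS reduction used as desymmetrisation: the (S)-catalyst, reading the quaternary α-carbon as the large group, should fix the carbinol as R and reduce the enantiotopic carbonyl reachable from the methyl face, which sets the quaternary carbon as R (hydroxyl cis to the chain); catecholborane at low temperature leaves the trisubstituted alkene alone, and the minor diastereomer is removed by chromatography.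

Step 4
Reactants: 7 (2R,3R)-3-hydroxy-2-methyl-2-(4-methylpent-3-en-1-yl)cyclopentan-1-one
Product: 8 (2R,3R)-2-methyl-2-(4-methylpent-3-en-1-yl)-3-(triethylsilyloxy)cyclopentan-1-one
Conditions: Et3SiCl, imidazole, DMF, 0 °C → rt
Reagents that add atoms: chlorotriethylsilane CC[Si](Cl)(CC)CC
Why: Silyl ether formation under weakly basic conditions (no retro-aldol) masks the carbinol, which serves only to tell the two former carbonyl carbons apart, against the organolithium reagents of step 5.

Step 5
Reactants: 8 (2R,3R)-2-methyl-2-(4-methylpent-3-en-1-yl)-3-(triethylsilyloxy)cyclopentan-1-one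
Product: 12 (3S,4R)-3-methyl-3-(4-methylpent-3-en-1-yl)-4-(triethylsilyloxy)cyclohex-1-en-1-yl trifluoromethanesulfonate, via lithium dibromomethyl alkoxide 9 (not isolated), via β-oxido carbenoid 10 (not isolated), via ring-enlarged lithium enolate 11 (not isolated)
Conditions: CH2Br2, LiN(iPr)2, THF, −90 °C, then 8; n-BuLi, −90 → −60 °C; PhNTf2, −78 → 0 °C; aq. NH4Cl
Reagents that add atoms: dibromomethane BrCBr; N-phenylbis(trifluoromethanesulfonimide) O=S(=O)(N(c1ccccc1)S(=O)(=O)C(F)(F)F)C(F)(F)F
Why: LiCHBr2 adds to the ketone to give alkoxide 9, Br/Li exchange with n-BuLi gives the β-oxido carbenoid 10, and the alkoxide-assisted 1,2-shift of a ring carbon to the carbenoid carbon with loss of LiBr enlarges the ring to the lithium enolate 11, which PhNTf2 traps on oxygen. The closest known reaction type is the β-oxido carbenoid (dibromomethyllithium) ring enlargement of cycloalkanones with trapping of the regiodefined enolate. No ring is closed from an open chain: the cyclohexene ring arises from the cyclopentanone by insertion of one carbon into the C(=O)–C(quaternary) bond. No new stereocentre is formed; the quaternary carbon migrates with retention (its descriptor changes from R to S only because substituent priorities change), the silyloxy carbon is untouched, and the transient carbinol and carbenoid centres become sp2. The step needs migration of the quaternary carbon rather than the ring methylene, which the higher migratory aptitude of the more substituted, electron-richer α-carbon toward the electrophilic carbenoid should secure; it also needs the enolate C=C on the side of the inserted carbon, which the mechanism guarantees, since that bond can only join the old carbonyl carbon to the inserted carbon and cannot move without a proton source.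

Step 6
Reactants: 12 (3S,4R)-3-methyl-3-(4-methylpent-3-en-1-yl)-4-(triethylsilyloxy)cyclohex-1-en-1-yl trifluoromethanesulfonate
Product: 13 (3S)-3-methyl-3-(4-methylpent-3-en-1-yl)-4-oxocyclohex-1-en-1-yl trifluoromethanesulfonate
Conditions: IBX, DMSO, rt → 35 °C
Reagents that add atoms: none
Why: Oxidative desilylation: IBX in DMSO is known to cleave triethylsilyl ethers and to oxidise the liberated secondary alcohol in the same pot, which should give the ketone directly; its α-carbon is quaternary, so neither epimerisation nor conjugation of the ring alkene is possible, and the alkenyl triflate and trisubstituted alkene are inert.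

Step 7
Reactants: 13 (3S)-3-methyl-3-(4-methylpent-3-en-1-yl)-4-oxocyclohex-1-en-1-yl trifluoromethanesulfonate
Product: 14 (3S,4S)-4-hydroxy-3-methyl-3-(4-methylpent-3-en-1-yl)cyclohex-1-en-1-yl trifluoromethanesulfonate
Conditions: (R)-2-methyl-CBS-oxazaborolidine (20 mol %), catecholborane, toluene, −78 °C
Reagents that add atoms: none
Why: CBS reduction under reagent control: the (R)-catalyst, again reading the quaternary α-carbon as the large group, should give the S-carbinol with the hydroxyl cis to the methyl group, overriding the small intrinsic bias of the ring; the alkenyl triflate and the alkene are untouched by catecholborane at −78 °C.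

Step 8
Reactants: 14 (3S,4S)-4-hydroxy-3-methyl-3-(4-methylpent-3-en-1-yl)cyclohex-1-en-1-yl trifluoromethanesulfonate
Product: 15 (3S,4S)-3-{2-[(2R)-3,3-dimethyloxiran-2-yl]ethyl}-4-hydroxy-3-methylcyclohex-1-en-1-yl trifluoromethanesulfonate
Conditions: D-fructose-derived Shi ketone (30 mol %), Oxone (2KHSO5·KHSO4·K2SO4), K2CO3, Bu4NHSO4, MeCN/CH2(OMe)2/aq. buffer pH 10.5, 0 °C
Reagents that add atoms: potassium peroxymonosulfate [K+].[O-]S(=O)(=O)OO
Why: Shi asymmetric epoxidation: the dioxirane from the D-fructose-derived ketone should epoxidise only the electron-rich trisubstituted alkene (the triflate-bearing ring alkene is electron-poor) through the spiro transition state that gives the R-epoxide, under reagent control remote from the ring stereocentres.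

Step 9
Reactants: 15 (3S,4S)-3-{2-[(2R)-3,3-dimethyloxiran-2-yl]ethyl}-4-hydroxy-3-methylcyclohex-1-en-1-yl trifluoromethanesulfonate; 16 (E)-1,2-bis(tributylstannyl)ethene
Product: 17 (1S,2S)-2-{2-[(2R)-3,3-dimethyloxiran-2-yl]ethyl}-2-methyl-4-[(E)-2-(tributylstannyl)ethenyl]cyclohex-3-en-1-ol
Conditions: 16 (4 equiv), Pd2(dba)3 (2.5 mol %), AsPh3 (20 mol %), NMP, rt → 40 °C
Reagents that add atoms: none
Why: Stille coupling of the alkenyl triflate with retention of the E geometry of the stannane; a large excess of 16 should suppress double coupling, and the neutral, chloride-free conditions spare epoxide and hydroxyl.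

Step 10
Reactants: 17 (1S,2S)-2-{2-[(2R)-3,3-dimethyloxiran-2-yl]ethyl}-2-methyl-4-[(E)-2-(tributylstannyl)ethenyl]cyclohex-3-en-1-ol (two molecules)
Product: 18 (1S,1'S,2S,2'S)-4,4'-[(1E,3E)-buta-1,3-diene-1,4-diyl]bis(2-{2-[(2R)-3,3-dimethyloxiran-2-yl]ethyl}-2-methylcyclohex-3-en-1-ol)
Conditions: CuCl (5 equiv), DMF, rt, dark, Ar
Reagents that add atoms: none
Why: CuCl-mediated oxidative homocoupling of an alkenylstannane (tin-to-copper transmetalation, then C–C coupling of the dienylcopper with retention of geometry) should join two molecules of 17 at the central bond of the bridge to give the E,E-diene and with it the C2-symmetric tetraene; no stereocentre is touched.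

**Compound list**

1 | 2-methylcyclopentane-1,3-dione | CC1C(=O)CCC1=O | starting material
2 | acrolein | C=CC=O | starting material
3 | 3-(1-methyl-2,5-dioxocyclopentyl)propanal | O=CCCC1(C)C(=O)CCC1=O | intermediate
4 | isopropyltriphenylphosphonium iodide | CC(C)[P+](c1ccccc1)(c1ccccc1)c1ccccc1.[I-] | starting material
5 | isopropylidenetriphenylphosphorane | CC(C)=P(c1ccccc1)(c1ccccc1)c1ccccc1 | intermediate (not isolated)
6 | 2-methyl-2-(4-methylpent-3-en-1-yl)cyclopentane-1,3-dione | CC(C)=CCCC1(C)C(=O)CCC1=O | intermediate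
7 | (2R,3R)-3-hydroxy-2-methyl-2-(4-methylpent-3-en-1-yl)cyclopentan-1-one | CC(C)=CCC[C@@]1(C)C(=O)CC[C@H]1O | intermediate
8 | (2R,3R)-2-methyl-2-(4-methylpent-3-en-1-yl)-3-(triethylsilyloxy)cyclopentan-1-one | CC(C)=CCC[C@@]1(C)C(=O)CC[C@H]1O[Si](CC)(CC)CC | intermediate
9 | lithium (2R,3R)-1-(dibromomethyl)-2-methyl-2-(4-methylpent-3-en-1-yl)-3-(triethylsilyloxy)cyclopentan-1-olate (C1 not controlled) | CC(C)=CCC[C@@]1(C)C(O[Li])(C(Br)Br)CC[C@H]1O[Si](CC)(CC)CC | intermediate (not isolated)
10 | lithium (2R,3R)-1-[bromo(lithio)methyl]-2-methyl-2-(4-methylpent-3-en-1-yl)-3-(triethylsilyloxy)cyclopentan-1-olate (β-oxido carbenoid) | CC(C)=CCC[C@@]1(C)C(O[Li])(C([Li])Br)CC[C@H]1O[Si](CC)(CC)CC | intermediate (not isolated)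
11 | lithium (3S,4R)-3-methyl-3-(4-methylpent-3-en-1-yl)-4-(triethylsilyloxy)cyclohex-1-en-1-olate | CC(C)=CCC[C@@]1(C)C=C(O[Li])CC[C@H]1O[Si](CC)(CC)CC | intermediate (not isolated)
12 | (3S,4R)-3-methyl-3-(4-methylpent-3-en-1-yl)-4-(triethylsilyloxy)cyclohex-1-en-1-yl trifluoromethanesulfonate | CC(C)=CCC[C@@]1(C)C=C(OS(=O)(=O)C(F)(F)F)CC[C@H]1O[Si](CC)(CC)CC | intermediate
13 | (3S)-3-methyl-3-(4-methylpent-3-en-1-yl)-4-oxocyclohex-1-en-1-yl trifluoromethanesulfonate | CC(C)=CCC[C@@]1(C)C=C(OS(=O)(=O)C(F)(F)F)CCC1=O | intermediate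
14 | (3S,4S)-4-hydroxy-3-methyl-3-(4-methylpent-3-en-1-yl)cyclohex-1-en-1-yl trifluoromethanesulfonate | CC(C)=CCC[C@@]1(C)C=C(OS(=O)(=O)C(F)(F)F)CC[C@@H]1O | intermediate
15 | (3S,4S)-3-{2-[(2R)-3,3-dimethyloxiran-2-yl]ethyl}-4-hydroxy-3-methylcyclohex-1-en-1-yl trifluoromethanesulfonate | CC1(C)O[C@@H]1CC[C@@]1(C)C=C(OS(=O)(=O)C(F)(F)F)CC[C@@H]1O | intermediate
16 | (E)-1,2-bis(tributylstannyl)ethene | CCCC[Sn](CCCC)(CCCC)/C=C/[Sn](CCCC)(CCCC)CCCC | starting material
17 | (1S,2S)-2-{2-[(2R)-3,3-dimethyloxiran-2-yl]ethyl}-2-methyl-4-[(E)-2-(tributylstannyl)ethenyl]cyclohex-3-en-1-ol | CC1(C)O[C@@H]1CC[C@@]1(C)C=C(/C=C/[Sn](CCCC)(CCCC)CCCC)CC[C@@H]1O | intermediate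
18 | (1S,1'S,2S,2'S)-4,4'-[(1E,3E)-buta-1,3-diene-1,4-diyl]bis(2-{2-[(2R)-3,3-dimethyloxiran-2-yl]ethyl}-2-methylcyclohex-3-en-1-ol) | CC1(C)O[C@@H]1CC[C@@]1(C)C=C(/C=C/C=C/C2=C[C@](C)(CC[C@H]3OC3(C)C)[C@@H](O)CC2)CC[C@@H]1O | target

**Step count**

Total step count: 10. Longest linear sequence: 10 steps (1 → 18); 16 is bought.

**Steps most likely to fail**

1. Step 5. The ring methylene may migrate in place of the quaternary carbon, or the hindered ketone may be deprotonated instead of attacked by LiCHBr2. The fallback sets out from 8 and comes back at 17; it uses the opposite migratory preference. BF3·OEt2-promoted ring enlargement of 8 with ethyl diazoacetate (Et2O, 0 °C), in which the less substituted methylene carbon migrates, should give ethyl (3R,4R)-3-methyl-3-(4-methylpent-3-en-1-yl)-2-oxo-4-(triethylsilyloxy)cyclohexane-1-carboxylate F1. NaH and PhNTf2 should convert it into the enol triflate ethyl (3R,4R)-3-methyl-3-(4-methylpent-3-en-1-yl)-4-(triethylsilyloxy)-2-(trifluoromethylsulfonyloxy)cyclohex-1-ene-1-carboxylate F2. Pd(OAc)2, PPh3, HCO2H and Bu3N (DMF, 60 °C) should reduce it to ethyl (3S,4R)-3-methyl-3-(4-methylpent-3-en-1-yl)-4-(triethylsilyloxy)cyclohex-1-ene-1-carboxylate F3, whose ring C=C can only lie between the former carbonyl carbon and the ester-bearing carbon. IBX in DMSO should give ethyl (3S)-3-methyl-3-(4-methylpent-3-en-1-yl)-4-oxocyclohex-1-ene-1-carboxylate F4. (R)-2-Methyl-CBS-oxazaborolidine with catecholborane should give ethyl (3S,4S)-4-hydroxy-3-methyl-3-(4-methylpent-3-en-1-yl)cyclohex-1-ene-1-carboxylate F5. Shi epoxidation should give ethyl (3S,4S)-3-{2-[(2R)-3,3-dimethyloxiran-2-yl]ethyl}-4-hydroxy-3-methylcyclohex-1-ene-1-carboxylate F6. iBu2AlH (CH2Cl2, −78 °C) should give (1S,2S)-2-{2-[(2R)-3,3-dimethyloxiran-2-yl]ethyl}-4-(hydroxymethyl)-2-methylcyclohex-3-en-1-ol F7, and MnO2 should give (3S,4S)-3-{2-[(2R)-3,3-dimethyloxiran-2-yl]ethyl}-4-hydroxy-3-methylcyclohex-1-ene-1-carbaldehyde F8. Takai-type stannyl-olefination of F8 (CrCl2, Bu3SnCHBr2, LiI, THF/DMF) should then give 17.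

2. Step 10. Tin-to-copper transmetalation of the tributylstannane may be slow, or the copper salt may trigger attack of the ring hydroxyl on the epoxide. The fallback sets out from 17 and comes back at 18; it replaces oxidative homocoupling by cross-coupling. Half of 17 is treated with I2 (CH2Cl2, NaHCO3, 0 °C) to give (1S,2S)-2-{2-[(2R)-3,3-dimethyloxiran-2-yl]ethyl}-4-[(E)-2-iodoethenyl]-2-methylcyclohex-3-en-1-ol F9 with retention of geometry. Stille coupling of F9 with the other half of 17 (Pd2(dba)3, AsPh3, NMP, rt) should give 18.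

3. Step 3. The catalyst may discriminate poorly between the methyl face and the chain face, that is, between the two enantiotopic carbonyl groups, which would erode enantiopurity at the quaternary carbon. The fallback sets out from 6 and comes back at 13; it is biocatalytic and exchanges the roles of the two ring carbonyl carbons. Baker's yeast (sucrose, H2O, 30 °C), reported to reduce 2-alkyl-2-methylcyclopentane-1,3-diones to (2S,3S)-ketols, should give (2S,3S)-3-hydroxy-2-methyl-2-(4-methylpent-3-en-1-yl)cyclopentan-1-one F10, the enantiomer of 7. Ketalisation of its ketone (ethylene glycol, PPTS, benzene, reflux) should give (6S,7S)-6-methyl-6-(4-methylpent-3-en-1-yl)-1,4-dioxaspiro[4.4]nonan-7-ol F11. Dess–Martin oxidation should give (6S)-6-methyl-6-(4-methylpent-3-en-1-yl)-1,4-dioxaspiro[4.4]nonan-7-one F12, in which the ketone now flanks the quaternary carbon in the same sense as in 8. The conditions of step 5 should give (6S)-6-methyl-6-(4-methylpent-3-en-1-yl)-1,4-dioxaspiro[4.5]dec-7-en-8-yl trifluoromethanesulfonate F13, and PPTS in acetone/H2O should release 13.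

**Further compounds**

F1 | step 5 | ethyl (3R,4R)-3-methyl-3-(4-methylpent-3-en-1-yl)-2-oxo-4-(triethylsilyloxy)cyclohexane-1-carboxylate | CC(C)=CCC[C@@]1(C)C(=O)C(C(=O)OCC)CC[C@H]1O[Si](CC)(CC)CC
F2 | step 5 | ethyl (3R,4R)-3-methyl-3-(4-methylpent-3-en-1-yl)-4-(triethylsilyloxy)-2-(trifluoromethylsulfonyloxy)cyclohex-1-ene-1-carboxylate | CC(C)=CCC[C@@]1(C)C(OS(=O)(=O)C(F)(F)F)=C(C(=O)OCC)CC[C@H]1O[Si](CC)(CC)CC
F3 | step 5 | ethyl (3S,4R)-3-methyl-3-(4-methylpent-3-en-1-yl)-4-(triethylsilyloxy)cyclohex-1-ene-1-carboxylate | CC(C)=CCC[C@@]1(C)C=C(C(=O)OCC)CC[C@H]1O[Si](CC)(CC)CC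
F4 | step 5 | ethyl (3S)-3-methyl-3-(4-methylpent-3-en-1-yl)-4-oxocyclohex-1-ene-1-carboxylate | CC(C)=CCC[C@@]1(C)C=C(C(=O)OCC)CCC1=O
F5 | step 5 | ethyl (3S,4S)-4-hydroxy-3-methyl-3-(4-methylpent-3-en-1-yl)cyclohex-1-ene-1-carboxylate | CC(C)=CCC[C@@]1(C)C=C(C(=O)OCC)CC[C@@H]1O
F6 | step 5 | ethyl (3S,4S)-3-{2-[(2R)-3,3-dimethyloxiran-2-yl]ethyl}-4-hydroxy-3-methylcyclohex-1-ene-1-carboxylate | CC1(C)O[C@@H]1CC[C@@]1(C)C=C(C(=O)OCC)CC[C@@H]1O
F7 | step 5 | (1S,2S)-2-{2-[(2R)-3,3-dimethyloxiran-2-yl]ethyl}-4-(hydroxymethyl)-2-methylcyclohex-3-en-1-ol | CC1(C)O[C@@H]1CC[C@@]1(C)C=C(CO)CC[C@@H]1O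
F8 | step 5 | (3S,4S)-3-{2-[(2R)-3,3-dimethyloxiran-2-yl]ethyl}-4-hydroxy-3-methylcyclohex-1-ene-1-carbaldehyde | CC1(C)O[C@@H]1CC[C@@]1(C)C=C(C=O)CC[C@@H]1O
F9 | step 10 | (1S,2S)-2-{2-[(2R)-3,3-dimethyloxiran-2-yl]ethyl}-4-[(E)-2-iodoethenyl]-2-methylcyclohex-3-en-1-ol | CC1(C)O[C@@H]1CC[C@@]1(C)C=C(/C=C/I)CC[C@@H]1O
F10 | step 3 | (2S,3S)-3-hydroxy-2-methyl-2-(4-methylpent-3-en-1-yl)cyclopentan-1-one | CC(C)=CCC[C@]1(C)C(=O)CC[C@@H]1O
F11 | step 3 | (6S,7S)-6-methyl-6-(4-methylpent-3-en-1-yl)-1,4-dioxaspiro[4.4]nonan-7-ol | CC(C)=CCC[C@]1(C)C2(OCCO2)CC[C@@H]1O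
F12 | step 3 | (6S)-6-methyl-6-(4-methylpent-3-en-1-yl)-1,4-dioxaspiro[4.4]nonan-7-one | CC(C)=CCC[C@@]1(C)C(=O)CCC12OCCO2
F13 | step 3 | (6S)-6-methyl-6-(4-methylpent-3-en-1-yl)-1,4-dioxaspiro[4.5]dec-7-en-8-yl trifluoromethanesulfonate | CC(C)=CCC[C@@]1(C)C=C(OS(=O)(=O)C(F)(F)F)CCC12OCCO2
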